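## The problem

Target 41 is one cyclohexane ring with a substituent on every carbon but one. The ring is numbered C1 (methyl, vinyl), C2 (CH2), C3 (acyloxy), C4 (1-carboxyvinyl), C5 (hydroxyl), C6 (3-hydroxyprop-1-en-2-yl); the configuration is 1S,3S,4S,5S,6R. The methyl group, the C6 alkenyl group, the C5 hydroxyl and the C4 acrylic acid lie on one face (β); the vinyl group and the C3 ester oxygen lie on the other (α). In the chair the methyl and the C5 hydroxyl are syn-axial and all other groups are equatorial.

The five stereocentres are contiguous and one is quaternary. C1 cannot be corrected later and must be set first, in absolute terms. It can then steer its neighbour C6 and, through its axial methyl, the face of a C5 carbonyl. The C5 oxygen can in turn place the C4 carbon, and the ring made in doing so can direct C3.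

Several groups are fragile:
- the cis γ-hydroxy α-methylene acid lactonises under acid and is a Michael acceptor;
- the (Z)-4-acetoxy-2-methylbut-2-enoate can isomerise to E, is cleaved by hydroxide, and would close to a butenolide if its acetate were lost;
- three terminal alkenes and a primary allylic alcohol rule out hydrogenation and late electrophilic oxidants.

The feature that opens the key step is that the C5 oxygen and the C4 acid carbon are cis on adjacent carbons. They form a latent cis-fused five-membered ring (O5, C5, C4, Cα, acid carbon). The C3 oxygen is trans to that ring. This is the pattern left when a radical tethered to O5 adds to C4 of a C3=C4 alkene and the C3 radical is trapped from the open face.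

## Retrosynthesis

**41 from 40.** The last cut removes three silicon-based groups: the C5 triethylsilyl ether, the primary TBDPS ether and the 2-(trimethylsilyl)ethyl ester. The free hydroxy acid cannot be carried through an acylation, and hydroxide cannot be used once the side-chain ester is in place. Fluoride spares the acetate and both esters. The forward step must release the acid without acid catalysis.

**40 from 33 and 38.** The C3 ester bond is cut next. The (Z)-acetoxy enoate survives neither enolate chemistry nor saponification, so it must enter after the acrylate is finished. Acid 38 comes from butenolide 34 via PMB ester 37; the ring of 34 fixes the Z geometry. The acylation must not isomerise the alkene.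

**33 from 28.** The acrylate ester, the C5 silyl ether and the free C3 hydroxyl are traced through 32 and 31 to α-methylene lactone 28. The lactone C–O bond is the protected form of the cis hydroxy acid. Opening it before the side chain arrives is the only point at which hydroxide is tolerated. A PMB ether on C3 is the one group removable by oxidation in the presence of three silyl groups.

**28 from 22.** The exocyclic methylene is cut (Eschenmoser methylenation of lactone 25). The lactone carbonyl is traced through lactol 24 and PMB ether 23 to the ethyl acetal 22. This leaves a bicyclic acetal with no acrylate and one free hydroxyl.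

**22 from 20 (key cut).** The C4–Cα bond and the C3–O bond are cut together, which opens the tetrahydrofuran and gives bromoacetal 20. Cutting C4–Cα alone (a reductive cyclisation) would leave C3 without oxygen. Cutting C3–C4 or C5–C6 would open the carbocycle and give up ring-based control. Precursor 20 has two fewer stereocentres and no C4 substituent. The forward step needs 5-exo closure onto C4 only, and capture of the C3 radical by O2 from the α face.

**20 from 18 and 19.** The acetal C–O bond is cut to allylic alcohol 18 and ethyl vinyl ether 19. Only the enol ether should react with the bromonium source.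

**18 from 14.** The C5 carbinol comes from enone 17 by 1,2-reduction. The C3=C4 alkene comes from loss of the C3 oxygen of β-hydroxy ketone 15, itself from silyl ether 14. Elimination through a mesylate, and not directly from the silyl ether, is chosen because the C6 centre becomes epimerisable once the enone exists. Base contact must therefore be short.

**14 from 9 and 11.** The C6–C(sp2) bond is cut to the regiodefined enol ether 9 and vinyl bromide 11 (from 10). The alkenyl group must enter anti to the axial C1 vinyl group. The chair is anchored by the equatorial C3 silyloxy and C1 methyl groups, so this gives the alkenyl group cis to methyl.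

**9 from 1.** The C1–vinyl bond is cut to β-methyl enone 7 and vinylmagnesium bromide 8. The methyl is placed in the enone and the vinyl group is the nucleophile, so 1,6-addition cannot occur and the vinyl group ends axial, as the next step requires. Enone 7 comes from enone 5 by methyl addition and dehydrogenation. Enone 5 comes from the meso diol 2 by enzymatic desymmetrisation (monoacetate 3). Diol 2 comes from the commercial all-cis triol 1, the hydrogenation product of phloroglucinol.

## Roads not taken

**Alternative 1: three-component methyl addition and enolate alkenylation.**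
- Cut: the C1–methyl and C6–alkenyl bonds are made in one flask. MeMgBr adds to vinyl enone A1 under Cu(OTf)2 with a chiral N-heterocyclic carbene ligand. The enolate is passed to zinc (ZnCl2) and coupled with bromide 11 under Pd(dba)2 (zerovalent palladium) and a bulky phosphine, giving A2.
- Merits: two bonds and two stereocentres in one operation. The C3 silyloxy group of A2 already has the configuration of the target's C3 oxygen.
- Weak points: copper reagents normally add 1,6 to a vinyl-conjugated enone, so 1,4-delivery rests on a ligand effect. In A2 the alkenyl group must sit cis to the methyl that has just entered axially; that is the equatorial position of the anchored chair, the face an incoming electrophile avoids. Copper, magnesium, zinc and palladium must coexist. Nothing is decided about C4 and C5, and using the retained C3 oxygen would mean alkylating C4 through an enolate with a β-silyloxy leaving group.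
- Comparison: this road is one step shorter than steps 5 and 7 of the chosen route, and it could in principle keep the C3 oxygen. The chosen plan sets against this the reversed roles of methyl and vinyl, which make the conjugate addition unambiguous and both new bonds axial, and the relay from C5 to C4 to C3 in the radical step.

**Alternative 2: carbonyl-ene closure of C5–C6.**
- Cut: C5–C6, back to open-chain aldehyde A3. Me2AlCl activates the aldehyde, C5 bonds to C6, and a hydrogen of the vinylic methyl shifts to oxygen, giving A4.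
- Merits: one step closes the ring, makes the C5 carbinol and the C6 centre, and creates the exocyclic methylene. The fragments can be joined convergently. No radical or peroxide chemistry is needed, and the C4 carbon skeleton is already in place.
- Weak points: A3 needs the quaternary C1 and the C3/C4 pair set in an open chain. C4 of A3 is both α to the aldehyde and allylic, so a Lewis acid can epimerise it or move the alkene into conjugation. The C3 ether is a β leaving group. This type of closure normally puts the hydroxyl and the new alkenyl group trans and diequatorial, whereas 41 needs them cis with the hydroxyl axial. A4 still requires oxidation of one of two allylic silyl ethers to the acid.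
- Comparison: convergence and the preinstalled C4 unit are better here. The chosen plan sets against this ring-based control of all five centres and a C5 configuration that follows the steric bias of the ring.

**Alternative 3: CrCl2-mediated ring closure at C3–C4.**
- Cut: C3–C4, back to aldehyde–allylic bromide A5. CrCl2 (divalent chromium) gives an allylchromium species (trivalent chromium) whose γ-carbon C4 adds to the C3 aldehyde, giving A6.
- Merits: the ring closure creates the α-methylene ester directly, so the acetal, lactone, methylenation and ring-opening steps disappear. C3–OH emerges free for acylation, and the anti C3–O/C4–C relation is the usual outcome of allylchromium additions.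
- Weak points: the cis relation of C4 to the C5 silyloxy group must come from 1,2-induction during the closure and is not secured. A5 is a crowded open chain with C1, C6 and C5 contiguous, and these must be built without a ring. The chromium alkoxide at C3 may lactonise onto the ester. Chromium is used in excess.
- Comparison: the endgame is clearly shorter, by about five steps. The chosen plan accepts the longer endgame because C1, C6 and C5 are set on a conformationally anchored ring and C4 is delivered intramolecularly from C5.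

Key step: step 12

Assumption (chemistry): the lipase acetylates the hydroxyl of meso diol 2 that leads to (1R,3S,5S)-3; if the enzyme at hand prefers the other hydroxyl, the same monoacetate is taken from hydrolase-mediated hydrolysis of the diacetate of 2.

## Route

Step 1
Reactants: 1 cis,cis-cyclohexane-1,3,5-triol
Product: 2 all-cis-5-[(tert-butyldimethylsilyl)oxy]cyclohexane-1,3-diol (meso)
Conditions: TBSCl (1 equiv), imidazole, DMF, 0 °C → rt; unreacted 1 recycled
Reagents that add atoms: tert-butyldimethylsilyl chloride, CC(C)(C)[Si](C)(C)Cl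
Why: Statistical monosilylation (silyl ether formation) of a triol with three equivalent hydroxyls; the mono-ether is meso, so only the degree of silylation needs control.

Step 2
Reactants: 2 all-cis-5-[(tert-butyldimethylsilyl)oxy]cyclohexane-1,3-diol
Product: 3 (1R,3S,5S)-3-hydroxy-5-[(tert-butyldimethylsilyl)oxy]cyclohexyl acetate
Conditions: lipase from Burkholderia cepacia (Amano PS), vinyl acetate, t-BuOMe, rt
Reagents that add atoms: vinyl acetate, CC(=O)OC=C
Why: Enzymatic desymmetrisation of a meso cis-1,3-diol by irreversible transesterification; the enzyme acylates one enantiotopic hydroxyl and supplies the only external stereochemical information of the route.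

Step 3
Reactants: 3 (1R,3S,5S)-3-hydroxy-5-[(tert-butyldimethylsilyl)oxy]cyclohexyl acetate
Product: 5 (5R)-5-[(tert-butyldimethylsilyl)oxy]cyclohex-2-en-1-one, via β-acetoxy ketone 4 (not isolated)
Conditions: Dess–Martin periodinane, CH2Cl2, 0 °C → rt; then DBU, 0 °C
Reagents that add atoms: none
Why: Alcohol oxidation followed by E1cB loss of acetate, a far better leaving group than silanolate, so the enone forms on the acetate side only and the silyloxy stereocentre is kept.

Step 4
Reactants: 5 (5R)-5-[(tert-butyldimethylsilyl)oxy]cyclohex-2-en-1-one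
Product: 7 (5R)-5-[(tert-butyldimethylsilyl)oxy]-3-methylcyclohex-2-en-1-one, via bromomagnesium enolate 6 (not isolated)
Conditions: MeMgBr, CuBr·SMe2 (10 mol%, monovalent copper), THF, −78 °C; then PhS(Cl)=N-t-Bu, −78 °C
Reagents that add atoms: methylmagnesium bromide, C[Mg]Br
Why: Copper-catalysed conjugate addition followed by dehydrogenation of the enolate with N-tert-butylbenzenesulfinimidoyl chloride (Mukaiyama dehydrogenation) gives the β-methyl enone in one flask; the transient methyl-bearing centre is erased and the enolate points away from the silyloxy group, so no β-elimination can occur.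

Step 5
Reactants: 7 (5R)-5-[(tert-butyldimethylsilyl)oxy]-3-methylcyclohex-2-en-1-one; 8 vinylmagnesium bromide
Product: 9 tert-butyl{[(1R,5S)-5-ethenyl-5-methyl-3-[(trimethylsilyl)oxy]cyclohex-3-en-1-yl]oxy}dimethylsilane
Conditions: CuBr·SMe2 (20 mol%), TMSCl, DMPU, THF, −78 → −40 °C; Et3N, aq. NaHCO3 work-up
Reagents that add atoms: chlorotrimethylsilane, C[Si](C)(C)Cl
Why: TMSCl-accelerated copper-catalysed 1,4-addition of a vinyl Grignard reagent to a β,β-disubstituted enone; the vinyl group enters axially and anti to the silyloxy group, which sets quaternary C1 (methyl β, vinyl α), and the enolate is trapped regiospecifically as its silyl enol ether.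

Step 6
Reactants: 10 2-bromoprop-2-en-1-ol
Product: 11 [(2-bromoprop-2-en-1-yl)oxy](tert-butyl)diphenylsilane
Conditions: TBDPSCl, imidazole, CH2Cl2, 0 °C → rt
Reagents that add atoms: tert-butyldiphenylsilyl chloride, CC(C)(C)[Si](Cl)(c1ccccc1)c1ccccc1
Why: Standard silylation of a primary allylic alcohol; the acid-stable TBDPS group is chosen so that it outlasts the later HF and aqueous HCl steps.

Step 7
Reactants: 9 tert-butyl{[(1R,5S)-5-ethenyl-5-methyl-3-[(trimethylsilyl)oxy]cyclohex-3-en-1-yl]oxy}dimethylsilane; 11 [(2-bromoprop-2-en-1-yl)oxy](tert-butyl)diphenylsilane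
Product: 14 (2R,3S,5R)-5-[(tert-butyldimethylsilyl)oxy]-2-{3-[(tert-butyldiphenylsilyl)oxy]prop-1-en-2-yl}-3-ethenyl-3-methylcyclohexan-1-one, via lithium enolate 12 (not isolated), via chlorozinc enolate 13 (not isolated)
Conditions: MeLi, THF, 0 °C; ZnCl2, 0 °C; then 11, Pd(dba)2 (5 mol%, zerovalent palladium), P(t-Bu)3 (10 mol%), THF, rt → 45 °C; pH 7 buffer work-up
Reagents that add atoms: none
Why: Regiospecific enolate release from the silyl enol ether and palladium-catalysed α-alkenylation of the zinc enolate (Negishi-type enolate coupling); on the chair anchored by the equatorial C3 silyloxy and C1 methyl groups the C6–C bond forms axially, anti to the axial C1 vinyl group, so the alkenyl group ends cis to methyl. The zinc enolate is not basic enough to remove the new equatorial C6–H, so the kinetic configuration is kept.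

Step 8
Reactants: 14 (2R,3S,5R)-5-[(tert-butyldimethylsilyl)oxy]-2-{3-[(tert-butyldiphenylsilyl)oxy]prop-1-en-2-yl}-3-ethenyl-3-methylcyclohexan-1-one
Product: 15 (2R,3S,5R)-2-{3-[(tert-butyldiphenylsilyl)oxy]prop-1-en-2-yl}-3-ethenyl-5-hydroxy-3-methylcyclohexan-1-one
Conditions: HF (48% aq.), MeCN, 0 °C
Reagents that add atoms: none
Why: Acidic desilylation; the secondary TBS ether is cleaved much faster than the primary TBDPS ether, and cold acid should cause neither retro-aldol cleavage nor enolisation at C6.

Step 9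
Reactants: 15 (2R,3S,5R)-2-{3-[(tert-butyldiphenylsilyl)oxy]prop-1-en-2-yl}-3-ethenyl-5-hydroxy-3-methylcyclohexan-1-one
Product: 17 (5S,6R)-6-{3-[(tert-butyldiphenylsilyl)oxy]prop-1-en-2-yl}-5-ethenyl-5-methylcyclohex-2-en-1-one, via mesylate 16 (not isolated)
Conditions: MsCl, Et3N, CH2Cl2, −20 → 0 °C
Reagents that add atoms: none
Why: Mesylation and E1cB elimination of the β-mesyloxy ketone; with a good leaving group every deprotonation at the unhindered C4 methylene is productive, so the enone forms after brief contact with a weak amine base and the hindered C6 centre, now α′ to the enone, is not equilibrated.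

Step 10
Reactants: 17 (5S,6R)-6-{3-[(tert-butyldiphenylsilyl)oxy]prop-1-en-2-yl}-5-ethenyl-5-methylcyclohex-2-en-1-one
Product: 18 (1R,5S,6R)-6-{3-[(tert-butyldiphenylsilyl)oxy]prop-1-en-2-yl}-5-ethenyl-5-methylcyclohex-2-en-1-ol
Conditions: NaBH4, CeCl3·7H2O, MeOH, −78 °C
Reagents that add atoms: none
Why: Luche 1,2-reduction; in the half-chair with the C6 group pseudo-equatorial the C1 methyl is pseudo-axial and shields the β face of the carbonyl, so hydride should enter from the α face and place the C5 hydroxyl cis to the C6 alkenyl group and the methyl.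

Step 11
Reactants: 18 (1R,5S,6R)-6-{3-[(tert-butyldiphenylsilyl)oxy]prop-1-en-2-yl}-5-ethenyl-5-methylcyclohex-2-en-1-ol; 19 ethyl vinyl ether
Product: 20 tert-butyl[(2-{(1R,2R,6S)-2-(2-bromo-1-ethoxyethoxy)-6-ethenyl-6-methylcyclohex-3-en-1-yl}prop-2-en-1-yl)oxy]diphenylsilane (acetal epimers)
Conditions: NBS, CH2Cl2, −40 → 0 °C
Reagents that add atoms: N-bromosuccinimide, O=C1CCC(=O)N1Br
Why: Haloacetalisation as used to prepare Ueno–Stork substrates; the electron-rich enol ether is brominated in preference to the three isolated alkenes and the C5 hydroxyl captures the oxocarbenium ion. The new acetal centre is of no consequence.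

Step 12
Reactants: 20 tert-butyl[(2-{(1R,2R,6S)-2-(2-bromo-1-ethoxyethoxy)-6-ethenyl-6-methylcyclohex-3-en-1-yl}prop-2-en-1-yl)oxy]diphenylsilane
Product: 22 (3aR,4S,6S,7R,7aS)-7-{3-[(tert-butyldiphenylsilyl)oxy]prop-1-en-2-yl}-2-ethoxy-6-ethenyl-6-methyloctahydro-1-benzofuran-4-ol (acetal epimers), via C3 hydroperoxide 21 (not isolated)
Conditions: Co(salen) (cobalt complex of N,N′-bis(salicylidene)ethylenediamine, divalent cobalt, 10 mol%), NaBH4, NaOH (aq.), EtOH, air admitted slowly, 40 °C
Reagents that add atoms: dioxygen, O=O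
Why: NaBH4 reduces the cobalt complex to a monovalent cobalt species that takes the bromine atom of 20 and releases the primary radical next to the acetal carbon; the closest known reaction type is the Ueno–Stork haloacetal cyclisation run with cobalt–salen, NaBH4 and air so that the cyclised radical ends as an alcohol. The radical closes 5-exo-trig onto C4 of the C3=C4 alkene: the two-atom O–CH(OEt) tether hangs from the β C5 oxygen and reaches only the neighbouring alkene carbon on that face, so the tetrahydrofuran is cis-fused and C4 is set by C5. The secondary C3 radical is captured by O2; its β face lies under the syn-axial C1 methyl and the axial C5–O bond of the new ring, so O2 enters from the α face, anti to the new C4–C bond, and hydroperoxide 21 is reduced in the flask to the equatorial alcohol, so C3 is set by the ring fusion. The vinyl group and the 1,1-disubstituted alkene do not compete because they could be reached only by six- or seven-membered closures, which are far slower than the 5-exo closure. The step needs cyclisation to precede oxygen capture of the primary radical; the acetal substituent accelerates ring closure and the slow admission of air keeps the oxygen concentration low.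

Step 13
Reactants: 22 (3aR,4S,6S,7R,7aS)-7-{3-[(tert-butyldiphenylsilyl)oxy]prop-1-en-2-yl}-2-ethoxy-6-ethenyl-6-methyloctahydro-1-benzofuran-4-ol
Product: 23 tert-butyl[(2-{(3aR,4S,6S,7R,7aS)-2-ethoxy-6-ethenyl-4-[(4-methoxybenzyl)oxy]-6-methyloctahydro-1-benzofuran-7-yl}prop-2-en-1-yl)oxy]diphenylsilane
Conditions: NaH, PMBCl, Bu4NI (cat.), DMF, 0 °C → rt
Reagents that add atoms: 4-methoxybenzyl chloride, COc1ccc(CCl)cc1
Why: Williamson etherification of the equatorial C3 hydroxyl; the acetal and the silyl ether are base-stable, and PMB is the one protecting group of the later sequence that can be removed by oxidation.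

Step 14
Reactants: 23 tert-butyl[(2-{(3aR,4S,6S,7R,7aS)-2-ethoxy-6-ethenyl-4-[(4-methoxybenzyl)oxy]-6-methyloctahydro-1-benzofuran-7-yl}prop-2-en-1-yl)oxy]diphenylsilane
Product: 24 (3aR,4S,6S,7R,7aS)-7-{3-[(tert-butyldiphenylsilyl)oxy]prop-1-en-2-yl}-6-ethenyl-4-[(4-methoxybenzyl)oxy]-6-methyloctahydro-1-benzofuran-2-ol (lactol epimers)
Conditions: HCl (1 M aq.), THF, rt
Reagents that add atoms: water, O
Why: Acid hydrolysis of a 2-ethoxytetrahydrofuran acetal, which is much faster than cleavage of the TBDPS or PMB ethers.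

Step 15
Reactants: 24 (3aR,4S,6S,7R,7aS)-7-{3-[(tert-butyldiphenylsilyl)oxy]prop-1-en-2-yl}-6-ethenyl-4-[(4-methoxybenzyl)oxy]-6-methyloctahydro-1-benzofuran-2-ol
Product: 25 (3aR,4S,6S,7R,7aS)-7-{3-[(tert-butyldiphenylsilyl)oxy]prop-1-en-2-yl}-6-ethenyl-4-[(4-methoxybenzyl)oxy]-6-methylhexahydro-1-benzofuran-2(3H)-one
Conditions: Pr4N[RuO4] (5 mol%, heptavalent ruthenium), N-methylmorpholine N-oxide, 4 Å MS, CH2Cl2, rt
Reagents that add atoms: none
Why: Ley–Griffith oxidation of a lactol to the γ-lactone; the alkenes and the PMB ether are inert under these conditions.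

Step 16
Reactants: 25 (3aR,4S,6S,7R,7aS)-7-{3-[(tert-butyldiphenylsilyl)oxy]prop-1-en-2-yl}-6-ethenyl-4-[(4-methoxybenzyl)oxy]-6-methylhexahydro-1-benzofuran-2(3H)-one
Product: 28 (3aR,4S,6S,7R,7aS)-7-{3-[(tert-butyldiphenylsilyl)oxy]prop-1-en-2-yl}-6-ethenyl-4-[(4-methoxybenzyl)oxy]-6-methyl-3-methylidenehexahydro-1-benzofuran-2(3H)-one, via Mannich base 26 (not isolated), via ammonium iodide 27 (not isolated)
Conditions: LiN(i-Pr)2, THF, −78 °C; [CH2=NMe2]I, −78 °C → rt; then MeI, MeOH, rt; then NaHCO3 (aq.), CH2Cl2, rt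
Reagents that add atoms: N,N-dimethylmethyleneiminium iodide, C=[N+](C)C.[I-]
Why: Eschenmoser methylenation (Mannich reaction of the lactone enolate, N-methylation, Hofmann-type elimination); the enolate has no β leaving group because the C3 and C5 oxygens are both γ, and the ring-fusion centres are not touched.

Step 17
Reactants: 28 (3aR,4S,6S,7R,7aS)-7-{3-[(tert-butyldiphenylsilyl)oxy]prop-1-en-2-yl}-6-ethenyl-4-[(4-methoxybenzyl)oxy]-6-methyl-3-methylidenehexahydro-1-benzofuran-2(3H)-one
Product: 31 2-[(1R,2S,3R,4S,6S)-3-{3-[(tert-butyldiphenylsilyl)oxy]prop-1-en-2-yl}-4-ethenyl-6-[(4-methoxybenzyl)oxy]-4-methyl-2-[(triethylsilyl)oxy]cyclohexyl]prop-2-enoic acid, via lithium carboxylate 29 (not isolated), via triethylsilyl ester 30 (not isolated)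
Conditions: LiOH·H2O, THF/H2O, rt; evaporation, toluene azeotrope; TESOTf, 2,6-lutidine, CH2Cl2, −78 → 0 °C; then THF/H2O, pH 5 buffer work-up
Reagents that add atoms: lithium hydroxide, [Li+].[OH-]; triethylsilyl trifluoromethanesulfonate, CC[Si](CC)(CC)OS(=O)(=O)C(F)(F)F
Why: Lactone saponification, silylation of the carboxylate and of the freed axial C5 hydroxyl, then selective hydrolysis of the labile silyl ester; capping the C5 oxygen prevents relactonisation from here on.

Step 18
Reactants: 31 2-[(1R,2S,3R,4S,6S)-3-{3-[(tert-butyldiphenylsilyl)oxy]prop-1-en-2-yl}-4-ethenyl-6-[(4-methoxybenzyl)oxy]-4-methyl-2-[(triethylsilyl)oxy]cyclohexyl]prop-2-enoic acid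
Product: 32 2-(trimethylsilyl)ethyl 2-[(1R,2S,3R,4S,6S)-3-{3-[(tert-butyldiphenylsilyl)oxy]prop-1-en-2-yl}-4-ethenyl-6-[(4-methoxybenzyl)oxy]-4-methyl-2-[(triethylsilyl)oxy]cyclohexyl]prop-2-enoate
Conditions: Me3SiCH2CH2OH, PPh3, DIAD, THF, 0 °C → rt
Reagents that add atoms: 2-(trimethylsilyl)ethanol, C[Si](C)(C)CCO
Why: Mitsunobu esterification, in which the hindered acid acts as the nucleophile toward the activated primary alcohol, so the acrylic acid needs no acyl activation; the ester is removable with fluoride.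

Step 19
Reactants: 32 2-(trimethylsilyl)ethyl 2-[(1R,2S,3R,4S,6S)-3-{3-[(tert-butyldiphenylsilyl)oxy]prop-1-en-2-yl}-4-ethenyl-6-[(4-methoxybenzyl)oxy]-4-methyl-2-[(triethylsilyl)oxy]cyclohexyl]prop-2-enoate
Product: 33 2-(trimethylsilyl)ethyl 2-[(1R,2S,3R,4S,6S)-3-{3-[(tert-butyldiphenylsilyl)oxy]prop-1-en-2-yl}-4-ethenyl-6-hydroxy-4-methyl-2-[(triethylsilyl)oxy]cyclohexyl]prop-2-enoate
Conditions: DDQ, CH2Cl2/pH 7 buffer, 0 °C → rt
Reagents that add atoms: none
Why: Oxidative cleavage of the PMB ether; the silyl ethers, the silylethyl ester and the isolated alkenes are inert to DDQ under buffered conditions.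

Step 20
Reactants: 34 3-methylfuran-2(5H)-one
Product: 37 4-methoxybenzyl (2Z)-4-(acetyloxy)-2-methylbut-2-enoate, via potassium carboxylate 35 (not isolated), via hydroxy ester 36 (not isolated)
Conditions: KOH, MeOH/H2O, rt, evaporation; PMBCl, DMF, rt; then Ac2O, pyridine, 0 °C
Reagents that add atoms: potassium hydroxide, [K+].[OH-]; 4-methoxybenzyl chloride, COc1ccc(CCl)cc1; acetic anhydride, CC(=O)OC(C)=O
Why: Saponification of the butenolide gives the hydroxy carboxylate with the Z geometry fixed by the ring; O-alkylation of the carboxylate and immediate acetylation of the primary alcohol cap both ends before the lactone can re-form.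

Step 21
Reactants: 37 4-methoxybenzyl (2Z)-4-(acetyloxy)-2-methylbut-2-enoate
Product: 38 (2Z)-4-(acetyloxy)-2-methylbut-2-enoic acid
Conditions: CF3CO2H, Et3SiH, CH2Cl2, 0 °C
Reagents that add atoms: none
Why: Acidolysis of the PMB ester with a silane as cation scavenger; no hydroxide is used, so the acetate stays in place, and brief cold acid should leave the Z alkene untouched.

Step 22
Reactants: 33 2-(trimethylsilyl)ethyl 2-[(1R,2S,3R,4S,6S)-3-{3-[(tert-butyldiphenylsilyl)oxy]prop-1-en-2-yl}-4-ethenyl-6-hydroxy-4-methyl-2-[(triethylsilyl)oxy]cyclohexyl]prop-2-enoate; 38 (2Z)-4-(acetyloxy)-2-methylbut-2-enoic acid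
Product: 40 2-(trimethylsilyl)ethyl 2-[(1R,2S,3R,4S,6S)-6-{[(2Z)-4-(acetyloxy)-2-methylbut-2-enoyl]oxy}-3-{3-[(tert-butyldiphenylsilyl)oxy]prop-1-en-2-yl}-4-ethenyl-4-methyl-2-[(triethylsilyl)oxy]cyclohexyl]prop-2-enoate, via mixed anhydride 39 (not isolated)
Conditions: 2,4,6-trichlorobenzoyl chloride, Et3N, toluene, rt; then 33, toluene, 75 °C (no DMAP)
Reagents that add atoms: none
Why: Yamaguchi-type esterification through the mixed anhydride without a nucleophilic catalyst, the protocol used for angelate (Z-2-methylbut-2-enoate) esters because it keeps Z to E isomerisation low; C3–OH is the only free hydroxyl.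

Step 23
Reactants: 40 2-(trimethylsilyl)ethyl 2-[(1R,2S,3R,4S,6S)-6-{[(2Z)-4-(acetyloxy)-2-methylbut-2-enoyl]oxy}-3-{3-[(tert-butyldiphenylsilyl)oxy]prop-1-en-2-yl}-4-ethenyl-4-methyl-2-[(triethylsilyl)oxy]cyclohexyl]prop-2-enoate
Product: 41 2-[(1S,2S,3R,4S,6S)-6-{[(2Z)-4-(acetyloxy)-2-methylbut-2-enoyl]oxy}-4-ethenyl-2-hydroxy-3-(3-hydroxyprop-1-en-2-yl)-4-methylcyclohexyl]prop-2-enoic acid
Conditions: Bu4NF, THF, 0 °C → rt; NH4Cl (aq.) work-up at pH 5–6
Reagents that add atoms: none
Why: Fluoride-induced cleavage of the triethylsilyl ether, the primary TBDPS ether and the 2-(trimethylsilyl)ethyl ester (β-elimination with loss of ethene); the acid is released as its carboxylate and protonated only in a weakly acidic work-up, so the cis γ-hydroxy acid should not lactonise.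

## Compound list

1 | cis,cis-cyclohexane-1,3,5-triol | O[C@H]1C[C@@H](O)C[C@@H](O)C1 | starting material
2 | all-cis-5-[(tert-butyldimethylsilyl)oxy]cyclohexane-1,3-diol (meso) | O[C@H]1C[C@@H](O)C[C@@H](O[Si](C)(C)C(C)(C)C)C1 | intermediate
3 | (1R,3S,5S)-3-hydroxy-5-[(tert-butyldimethylsilyl)oxy]cyclohexyl acetate | O[C@H]1C[C@@H](OC(C)=O)C[C@@H](O[Si](C)(C)C(C)(C)C)C1 | intermediate
4 | (1S,5R)-3-oxo-5-[(tert-butyldimethylsilyl)oxy]cyclohexyl acetate | O=C1C[C@@H](OC(C)=O)C[C@@H](O[Si](C)(C)C(C)(C)C)C1 | intermediate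
5 | (5R)-5-[(tert-butyldimethylsilyl)oxy]cyclohex-2-en-1-one | O=C1C=CC[C@@H](O[Si](C)(C)C(C)(C)C)C1 | intermediate
6 | bromomagnesium enolate of trans-5-[(tert-butyldimethylsilyl)oxy]-3-methylcyclohexan-1-one | C[C@@H]1C[C@@H](O[Si](C)(C)C(C)(C)C)CC(O[Mg]Br)=C1 | intermediate
7 | (5R)-5-[(tert-butyldimethylsilyl)oxy]-3-methylcyclohex-2-en-1-one | CC1=CC(=O)C[C@H](O[Si](C)(C)C(C)(C)C)C1 | intermediate
8 | vinylmagnesium bromide | C=C[Mg]Br | starting material
9 | tert-butyl{[(1R,5S)-5-ethenyl-5-methyl-3-[(trimethylsilyl)oxy]cyclohex-3-en-1-yl]oxy}dimethylsilane | C=C[C@]1(C)C[C@@H](O[Si](C)(C)C(C)(C)C)CC(O[Si](C)(C)C)=C1 | intermediate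
10 | 2-bromoprop-2-en-1-ol | OCC(Br)=C | starting material
11 | [(2-bromoprop-2-en-1-yl)oxy](tert-butyl)diphenylsilane | C=C(Br)CO[Si](c1ccccc1)(c1ccccc1)C(C)(C)C | intermediate
12 | lithium enolate derived from 9 (C5–OLi, C5=C6) | C=C[C@]1(C)C[C@@H](O[Si](C)(C)C(C)(C)C)CC(O[Li])=C1 | intermediate
13 | chlorozinc enolate derived from 12 | C=C[C@]1(C)C[C@@H](O[Si](C)(C)C(C)(C)C)CC(O[Zn]Cl)=C1 | intermediate
14 | (2R,3S,5R)-5-[(tert-butyldimethylsilyl)oxy]-2-{3-[(tert-butyldiphenylsilyl)oxy]prop-1-en-2-yl}-3-ethenyl-3-methylcyclohexan-1-one | C=C[C@]1(C)C[C@@H](O[Si](C)(C)C(C)(C)C)CC(=O)[C@H]1C(=C)CO[Si](c2ccccc2)(c2ccccc2)C(C)(C)C | intermediate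
15 | (2R,3S,5R)-2-{3-[(tert-butyldiphenylsilyl)oxy]prop-1-en-2-yl}-3-ethenyl-5-hydroxy-3-methylcyclohexan-1-one | C=C[C@]1(C)C[C@@H](O)CC(=O)[C@H]1C(=C)CO[Si](c2ccccc2)(c2ccccc2)C(C)(C)C | intermediate
16 | methanesulfonate of 15 at the C3 hydroxyl | C=C[C@]1(C)C[C@@H](OS(C)(=O)=O)CC(=O)[C@H]1C(=C)CO[Si](c2ccccc2)(c2ccccc2)C(C)(C)C | intermediate
17 | (5S,6R)-6-{3-[(tert-butyldiphenylsilyl)oxy]prop-1-en-2-yl}-5-ethenyl-5-methylcyclohex-2-en-1-one | C=C[C@]1(C)CC=CC(=O)[C@H]1C(=C)CO[Si](c2ccccc2)(c2ccccc2)C(C)(C)C | intermediate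
18 | (1R,5S,6R)-6-{3-[(tert-butyldiphenylsilyl)oxy]prop-1-en-2-yl}-5-ethenyl-5-methylcyclohex-2-en-1-ol | C=C[C@]1(C)CC=C[C@@H](O)[C@H]1C(=C)CO[Si](c2ccccc2)(c2ccccc2)C(C)(C)C | intermediate
19 | ethyl vinyl ether | C=COCC | starting material
20 | tert-butyl[(2-{(1R,2R,6S)-2-(2-bromo-1-ethoxyethoxy)-6-ethenyl-6-methylcyclohex-3-en-1-yl}prop-2-en-1-yl)oxy]diphenylsilane (acetal epimers) | C=C[C@]1(C)CC=C[C@@H](OC(OCC)CBr)[C@H]1C(=C)CO[Si](c2ccccc2)(c2ccccc2)C(C)(C)C | intermediate
21 | C3 hydroperoxide of the cyclised cis-fused acetal (hydroperoxy in place of the hydroxyl of 22) | C=C[C@]1(C)C[C@H](OO)[C@H]2CC(OCC)O[C@H]2[C@H]1C(=C)CO[Si](c3ccccc3)(c3ccccc3)C(C)(C)C | intermediate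
22 | (3aR,4S,6S,7R,7aS)-7-{3-[(tert-butyldiphenylsilyl)oxy]prop-1-en-2-yl}-2-ethoxy-6-ethenyl-6-methyloctahydro-1-benzofuran-4-ol (acetal epimers) | C=C[C@]1(C)C[C@H](O)[C@H]2CC(OCC)O[C@H]2[C@H]1C(=C)CO[Si](c3ccccc3)(c3ccccc3)C(C)(C)C | intermediate
23 | tert-butyl[(2-{(3aR,4S,6S,7R,7aS)-2-ethoxy-6-ethenyl-4-[(4-methoxybenzyl)oxy]-6-methyloctahydro-1-benzofuran-7-yl}prop-2-en-1-yl)oxy]diphenylsilane | C=C[C@]1(C)C[C@H](OCc3ccc(OC)cc3)[C@H]2CC(OCC)O[C@H]2[C@H]1C(=C)CO[Si](c4ccccc4)(c4ccccc4)C(C)(C)C | intermediate
24 | (3aR,4S,6S,7R,7aS)-7-{3-[(tert-butyldiphenylsilyl)oxy]prop-1-en-2-yl}-6-ethenyl-4-[(4-methoxybenzyl)oxy]-6-methyloctahydro-1-benzofuran-2-ol (lactol epimers) | C=C[C@]1(C)C[C@H](OCc3ccc(OC)cc3)[C@H]2CC(O)O[C@H]2[C@H]1C(=C)CO[Si](c4ccccc4)(c4ccccc4)C(C)(C)C | intermediate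
25 | (3aR,4S,6S,7R,7aS)-7-{3-[(tert-butyldiphenylsilyl)oxy]prop-1-en-2-yl}-6-ethenyl-4-[(4-methoxybenzyl)oxy]-6-methylhexahydro-1-benzofuran-2(3H)-one | C=C[C@]1(C)C[C@H](OCc3ccc(OC)cc3)[C@H]2CC(=O)O[C@H]2[C@H]1C(=C)CO[Si](c4ccccc4)(c4ccccc4)C(C)(C)C | intermediate
26 | 3-[(dimethylamino)methyl] derivative of lactone 25 (Mannich base, C3 epimers of the lactone ring) | C=C[C@]1(C)C[C@H](OCc3ccc(OC)cc3)[C@H]2C(CN(C)C)C(=O)O[C@H]2[C@H]1C(=C)CO[Si](c4ccccc4)(c4ccccc4)C(C)(C)C | intermediate
27 | trimethylammonium iodide derived from 26 | C=C[C@]1(C)C[C@H](OCc3ccc(OC)cc3)[C@H]2C(C[N+](C)(C)C)C(=O)O[C@H]2[C@H]1C(=C)CO[Si](c4ccccc4)(c4ccccc4)C(C)(C)C.[I-] | intermediate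
28 | (3aR,4S,6S,7R,7aS)-7-{3-[(tert-butyldiphenylsilyl)oxy]prop-1-en-2-yl}-6-ethenyl-4-[(4-methoxybenzyl)oxy]-6-methyl-3-methylidenehexahydro-1-benzofuran-2(3H)-one | C=C[C@]1(C)C[C@H](OCc3ccc(OC)cc3)[C@H]2C(=C)C(=O)O[C@H]2[C@H]1C(=C)CO[Si](c4ccccc4)(c4ccccc4)C(C)(C)C | intermediate
29 | lithium salt of the C5-hydroxy acrylic acid from opening of 28 | C=C[C@]1(C)C[C@H](OCc2ccc(OC)cc2)[C@@H](C(=C)C(=O)[O-])[C@@H](O)[C@H]1C(=C)CO[Si](c3ccccc3)(c3ccccc3)C(C)(C)C.[Li+] | intermediate
30 | triethylsilyl ester of acid 31 (C5 triethylsilyl ether) | C=C[C@]1(C)C[C@H](OCc2ccc(OC)cc2)[C@@H](C(=C)C(=O)O[Si](CC)(CC)CC)[C@@H](O[Si](CC)(CC)CC)[C@H]1C(=C)CO[Si](c3ccccc3)(c3ccccc3)C(C)(C)C | intermediate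
31 | 2-[(1R,2S,3R,4S,6S)-3-{3-[(tert-butyldiphenylsilyl)oxy]prop-1-en-2-yl}-4-ethenyl-6-[(4-methoxybenzyl)oxy]-4-methyl-2-[(triethylsilyl)oxy]cyclohexyl]prop-2-enoic acid | C=C[C@]1(C)C[C@H](OCc2ccc(OC)cc2)[C@@H](C(=C)C(=O)O)[C@@H](O[Si](CC)(CC)CC)[C@H]1C(=C)CO[Si](c3ccccc3)(c3ccccc3)C(C)(C)C | intermediate
32 | 2-(trimethylsilyl)ethyl ester of 31 | C=C[C@]1(C)C[C@H](OCc2ccc(OC)cc2)[C@@H](C(=C)C(=O)OCC[Si](C)(C)C)[C@@H](O[Si](CC)(CC)CC)[C@H]1C(=C)CO[Si](c3ccccc3)(c3ccccc3)C(C)(C)C | intermediate
33 | 2-(trimethylsilyl)ethyl 2-[(1R,2S,3R,4S,6S)-3-{3-[(tert-butyldiphenylsilyl)oxy]prop-1-en-2-yl}-4-ethenyl-6-hydroxy-4-methyl-2-[(triethylsilyl)oxy]cyclohexyl]prop-2-enoate | C=C[C@]1(C)C[C@H](O)[C@@H](C(=C)C(=O)OCC[Si](C)(C)C)[C@@H](O[Si](CC)(CC)CC)[C@H]1C(=C)CO[Si](c2ccccc2)(c2ccccc2)C(C)(C)C | intermediate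
34 | 3-methylfuran-2(5H)-one | CC1=CCOC1=O | starting material
35 | potassium (2Z)-4-hydroxy-2-methylbut-2-enoate | [K+].[O-]C(=O)/C(C)=C\CO | intermediate
36 | 4-methoxybenzyl (2Z)-4-hydroxy-2-methylbut-2-enoate | COc1ccc(COC(=O)/C(C)=C\CO)cc1 | intermediate
37 | 4-methoxybenzyl (2Z)-4-(acetyloxy)-2-methylbut-2-enoate | COc1ccc(COC(=O)/C(C)=C\COC(C)=O)cc1 | intermediate
38 | (2Z)-4-(acetyloxy)-2-methylbut-2-enoic acid | OC(=O)/C(C)=C\COC(C)=O | intermediate
39 | (2Z)-4-(acetyloxy)-2-methylbut-2-enoic 2,4,6-trichlorobenzoic anhydride | O=C(OC(=O)/C(C)=C\COC(C)=O)c1c(Cl)cc(Cl)cc1Cl | intermediate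
40 | 2-(trimethylsilyl)ethyl 2-[(1R,2S,3R,4S,6S)-6-{[(2Z)-4-(acetyloxy)-2-methylbut-2-enoyl]oxy}-3-{3-[(tert-butyldiphenylsilyl)oxy]prop-1-en-2-yl}-4-ethenyl-4-methyl-2-[(triethylsilyl)oxy]cyclohexyl]prop-2-enoate | C=C[C@]1(C)C[C@H](OC(=O)/C(C)=C\COC(C)=O)[C@@H](C(=C)C(=O)OCC[Si](C)(C)C)[C@@H](O[Si](CC)(CC)CC)[C@H]1C(=C)CO[Si](c2ccccc2)(c2ccccc2)C(C)(C)C | intermediate
41 | 2-[(1S,2S,3R,4S,6S)-6-{[(2Z)-4-(acetyloxy)-2-methylbut-2-enoyl]oxy}-4-ethenyl-2-hydroxy-3-(3-hydroxyprop-1-en-2-yl)-4-methylcyclohexyl]prop-2-enoic acid | C=C[C@]1(C)C[C@H](OC(=O)/C(C)=C\COC(C)=O)[C@@H](C(=C)C(=O)O)[C@@H](O)[C@H]1C(=C)CO | target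

## Step count and least certain steps

Total: 23 steps. Longest linear sequence: 20 steps (steps 1–5, 7–19, 22 and 23); steps 6, 20 and 21 prepare the two side pieces 11 and 38.

**Step 12 (key step).** Two things may go wrong. The primary radical may be captured by oxygen before it cyclises, because oxygen capture is close to diffusion-controlled. The cobalt-bound peroxide at C3 may also collapse to a ketone that borohydride then reduces from the open α face, which would cost the facial control at C3. The fallback leaves the cobalt–hydride manifold for a tin radical chain. It sets out from 20: Bu3SnH is added slowly in toluene at 0 °C under a stream of dry air, so the peroxyl radical is reduced by hydrogen-atom transfer to hydroperoxide 21, which is then reduced separately with PPh3. It returns to the route at 22 and makes no new compound.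

**Step 7.** Coupling at an enolate carbon next to a quaternary centre may be slow, so protonation of the enolate or side reactions of the alkenylpalladium species carrying an allylic silyl ether could take over. Any deprotonation of the product would also erode the C6 configuration. The fallback sets out from 9 and changes how the oxygen of the side arm is introduced. The zinc enolate is coupled with 2-bromopropene, a much smaller electrophile, to give (2S,3S,5R)-5-[(tert-butyldimethylsilyl)oxy]-3-ethenyl-3-methyl-2-(prop-1-en-2-yl)cyclohexan-1-one F1. Allylic hydroxylation of the isopropenyl methyl with catalytic SeO2 and t-BuOOH gives (2R,3S,5R)-5-[(tert-butyldimethylsilyl)oxy]-3-ethenyl-2-(3-hydroxyprop-1-en-2-yl)-3-methylcyclohexan-1-one F2 (the vinyl group has no allylic hydrogen). Silylation with TBDPSCl and imidazole returns to the route at 14.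

**Step 10.** Facial selectivity may be poor if the half-chair with the C6 group pseudo-axial reacts, since its β face is then no longer shielded by the methyl. The fallback sets out from 17. The reduction mixture is separated and the unwanted epimer, (1S,5S,6R)-6-{3-[(tert-butyldiphenylsilyl)oxy]prop-1-en-2-yl}-5-ethenyl-5-methylcyclohex-2-en-1-ol F3, is inverted by Mitsunobu reaction with 4-nitrobenzoic acid (PPh3, DIAD) to (1R,5S,6R)-6-{3-[(tert-butyldiphenylsilyl)oxy]prop-1-en-2-yl}-5-ethenyl-5-methylcyclohex-2-en-1-yl 4-nitrobenzoate F4. Methanolysis (K2CO3, MeOH) returns to the route at 18. Allylic transposition during the Mitsunobu step would have to be watched.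

**Step 17.** Hydroxide may add to the α-methylene lactone in conjugate fashion, and the hydroxy carboxylate may relactonise during silylation while its carboxyl is activated as the silyl ester. The fallback sets out from Mannich base 26, isolated after the first half of step 16, so the acceptor alkene is masked as its amine. Saponification and silylation as in step 17 give 2-[(1R,2S,3R,4S,6S)-3-{3-[(tert-butyldiphenylsilyl)oxy]prop-1-en-2-yl}-4-ethenyl-6-[(4-methoxybenzyl)oxy]-4-methyl-2-[(triethylsilyl)oxy]cyclohexyl]-3-(dimethylamino)propanoic acid F5. Mitsunobu esterification with 2-(trimethylsilyl)ethanol gives its 2-(trimethylsilyl)ethyl ester F6. N-methylation with MeI and elimination with NaHCO3 then unveil the acrylate and return to the route at 32.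

**Step 22.** The Z alkene may isomerise to E while the acid is activated, and acylation of a secondary hydroxyl flanked by the substituted C4 may be slow at a temperature that is still safe for the geometry. The fallback sets out from 33 and builds the alkene on the substrate. Acylation with 2-[bis(2,2,2-trifluoroethoxy)phosphoryl]propanoic acid (carbodiimide, DMAP) gives 2-(trimethylsilyl)ethyl 2-[(1R,2S,3R,4S,6S)-6-({2-[bis(2,2,2-trifluoroethoxy)phosphoryl]propanoyl}oxy)-3-{3-[(tert-butyldiphenylsilyl)oxy]prop-1-en-2-yl}-4-ethenyl-4-methyl-2-[(triethylsilyl)oxy]cyclohexyl]prop-2-enoate F7. Still–Gennari olefination with 2-oxoethyl acetate (KN(SiMe3)2, 18-crown-6, THF, −78 °C) is Z-selective for such α-methyl phosphonates and returns to the route at 40.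

## Further compounds

F0 | step 12 | none | none
F1 | step 7 | (2S,3S,5R)-5-[(tert-butyldimethylsilyl)oxy]-3-ethenyl-3-methyl-2-(prop-1-en-2-yl)cyclohexan-1-one | C=C[C@]1(C)C[C@@H](O[Si](C)(C)C(C)(C)C)CC(=O)[C@H]1C(C)=C
F2 | step 7 | (2R,3S,5R)-5-[(tert-butyldimethylsilyl)oxy]-3-ethenyl-2-(3-hydroxyprop-1-en-2-yl)-3-methylcyclohexan-1-one | C=C[C@]1(C)C[C@@H](O[Si](C)(C)C(C)(C)C)CC(=O)[C@H]1C(=C)CO
F3 | step 10 | (1S,5S,6R)-6-{3-[(tert-butyldiphenylsilyl)oxy]prop-1-en-2-yl}-5-ethenyl-5-methylcyclohex-2-en-1-ol | C=C[C@]1(C)CC=C[C@H](O)[C@H]1C(=C)CO[Si](c2ccccc2)(c2ccccc2)C(C)(C)C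
F4 | step 10 | (1R,5S,6R)-6-{3-[(tert-butyldiphenylsilyl)oxy]prop-1-en-2-yl}-5-ethenyl-5-methylcyclohex-2-en-1-yl 4-nitrobenzoate | C=C[C@]1(C)CC=C[C@@H](OC(=O)c2ccc(cc2)[N+](=O)[O-])[C@H]1C(=C)CO[Si](c3ccccc3)(c3ccccc3)C(C)(C)C
F5 | step 17 | 2-[(1R,2S,3R,4S,6S)-3-{3-[(tert-butyldiphenylsilyl)oxy]prop-1-en-2-yl}-4-ethenyl-6-[(4-methoxybenzyl)oxy]-4-methyl-2-[(triethylsilyl)oxy]cyclohexyl]-3-(dimethylamino)propanoic acid (epimers at the amino acid carbon) | C=C[C@]1(C)C[C@H](OCc2ccc(OC)cc2)[C@@H](C(CN(C)C)C(=O)O)[C@@H](O[Si](CC)(CC)CC)[C@H]1C(=C)CO[Si](c3ccccc3)(c3ccccc3)C(C)(C)C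
F6 | step 17 | 2-(trimethylsilyl)ethyl ester of F5 | C=C[C@]1(C)C[C@H](OCc2ccc(OC)cc2)[C@@H](C(CN(C)C)C(=O)OCC[Si](C)(C)C)[C@@H](O[Si](CC)(CC)CC)[C@H]1C(=C)CO[Si](c3ccccc3)(c3ccccc3)C(C)(C)C
F7 | step 22 | 2-(trimethylsilyl)ethyl 2-[(1R,2S,3R,4S,6S)-6-({2-[bis(2,2,2-trifluoroethoxy)phosphoryl]propanoyl}oxy)-3-{3-[(tert-butyldiphenylsilyl)oxy]prop-1-en-2-yl}-4-ethenyl-4-methyl-2-[(triethylsilyl)oxy]cyclohexyl]prop-2-enoate | C=C[C@]1(C)C[C@H](OC(=O)C(C)P(=O)(OCC(F)(F)F)OCC(F)(F)F)[C@@H](C(=C)C(=O)OCC[Si](C)(C)C)[C@@H](O[Si](CC)(CC)CC)[C@H]1C(=C)CO[Si](c2ccccc2)(c2ccccc2)C(C)(C)C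
A1 | alternative 1 | (5S)-5-[(tert-butyldimethylsilyl)oxy]-3-ethenylcyclohex-2-en-1-one | C=CC1=CC(=O)C[C@@H](O[Si](C)(C)C(C)(C)C)C1
A2 | alternative 1 | (2R,3S,5S)-5-[(tert-butyldimethylsilyl)oxy]-2-{3-[(tert-butyldiphenylsilyl)oxy]prop-1-en-2-yl}-3-ethenyl-3-methylcyclohexan-1-one | C=C[C@]1(C)C[C@H](O[Si](C)(C)C(C)(C)C)CC(=O)[C@H]1C(=C)CO[Si](c2ccccc2)(c2ccccc2)C(C)(C)C
A3 | alternative 2 | open-chain aldehyde: C5 formyl, C4 3-[(triethylsilyl)oxy]prop-1-en-2-yl, C3 4-methoxybenzyl ether, C1 methyl and vinyl, C6=C(CH3)CH2OTBS alkene with the methyl cis to C1 | O=C[C@H](C(=C)CO[Si](CC)(CC)CC)[C@@H](OCc1ccc(OC)cc1)C[C@@](C)(C=C)/C=C(\C)CO[Si](C)(C)C(C)(C)C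
A4 | alternative 2 | cyclised homoallylic alcohol: free C5 hydroxyl, C3 4-methoxybenzyl ether, C4 3-[(triethylsilyl)oxy]prop-1-en-2-yl, C6 3-[(tert-butyldimethylsilyl)oxy]prop-1-en-2-yl, ring configuration as in 41 | C=C[C@]1(C)C[C@H](OCc2ccc(OC)cc2)[C@@H](C(=C)CO[Si](CC)(CC)CC)[C@@H](O)[C@H]1C(=C)CO[Si](C)(C)C(C)(C)C
A5 | alternative 3 | open-chain C3 aldehyde carrying a (Z)-2-(bromomethyl)acrylate 2-(trimethylsilyl)ethyl ester at C4, C5 silyl ether, C6 3-[(tert-butyldimethylsilyl)oxy]prop-1-en-2-yl, C1 methyl and vinyl | O=CC[C@@](C)(C=C)[C@H](C(=C)CO[Si](C)(C)C(C)(C)C)[C@H](O[Si](C)(C)C(C)(C)C)/C=C(\CBr)C(=O)OCC[Si](C)(C)C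
A6 | alternative 3 | cyclohexanol with free C3 hydroxyl, C4 2-(trimethylsilyl)ethyl acrylate, C5 tert-butyldimethylsilyl ether, C6 3-[(tert-butyldimethylsilyl)oxy]prop-1-en-2-yl, ring configuration as in 41 | C=C[C@]1(C)C[C@H](O)[C@@H](C(=C)C(=O)OCC[Si](C)(C)C)[C@@H](O[Si](C)(C)C(C)(C)C)[C@H]1C(=C)CO[Si](C)(C)C(C)(C)C
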